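**Plan**

- Cuts: (a) the ester C–O bond joining the two halves, at the CH2–O of the tertiary carbinol (made by carboxylate opening of a spiro-epoxide); (b) the lactone O–CH2 bond; (c) the ring-fusion C–C bond between the carbon alpha to the lactone carbonyl and the allylic ring-fusion CH.
- Enabling feature: with the carbinol carbon taken back to a ketone, the lactone alpha-carbon is the central carbon of a β-keto ester (a diazo/carbene site). The seven-membered ring atoms O–CH2–C(CO2H)=CH–CH(fusion) are the strain-released form of a cis-2-vinylcyclopropanecarboxylate whose vinyl group is an acrylate.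
- Lactone half, forward: Michael adduct → dienoate → diazo β-keto ester → copper-carbene cyclopropanation that closes the cyclohexanone (fusion bond) and a cyclopropane at once → spiro-epoxide → union with the second half → fluoride-triggered cyclopropane opening to the seven-membered lactone → ester cleavage.
- Cyclohexene half, forward: the same Michael adduct → (R)-cryptone → trans conjugate vinylation/enol triflate → aldehyde → Morita–Baylis–Hillman-type adduct → hydroxymethylation, acetate transposition and hydrolysis to the (E)-2-(hydroxymethyl)acrylic acid.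
- Stereochemistry: the isopropyl centres of both halves come from one aminocatalytic Michael addition. The two ring-fusion centres and the carbinol centre follow by relay (carbene face, ylide attack anti to the cyclopropane, protonation to the trans-fused lactone). Trans vinyl/isopropyl comes from anti cuprate addition, and both (E)-enoates from steps that fix the geometry.

Key step: step 7

Remark: the sense of induction in step 1 is assigned by analogy with prolinol silyl ether Michael additions of aldehydes (the (R)-catalyst is taken to give the (R)-aldehyde). Compounds 17 to 19 are carried as carbinol epimers because that centre becomes sp2 in step 14.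

Step 1
Reactants: 1 3-methylbutanal; 2 but-3-en-2-one
Product: 3 (2R)-5-oxo-2-(propan-2-yl)hexanal
Conditions: (R)-2-[diphenyl(trimethylsilyloxy)methyl]pyrrolidine (5 mol%), ethyl 3,4-dihydroxybenzoate (20 mol%), neat, 4 °C
Reagents that add atoms: none
Why: Enamine-catalysed Michael addition of the aldehyde to the vinyl ketone, in which the diaryl(silyloxy)methyl group shields one face of the (E)-enamine so that the new C–C bond should form on the face that gives the (R)-aldehyde.

Step 2
Reactants: 4 tert-butyl 2-(bromomethyl)prop-2-enoate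
Product: 5 tert-butyl 2-[(diethoxyphosphoryl)methyl]prop-2-enoate
Conditions: P(OEt)3 (1.2 equiv, neat), hydroquinone (trace), 90 °C, EtBr distilled off
Reagents that add atoms: triethyl phosphite, CCOP(OCC)OCC
Why: Michaelis–Arbuzov reaction of an allylic bromide, for which direct and allylic attack by phosphorus lead to the same phosphonate.

Step 3
Reactants: 3 (2R)-5-oxo-2-(propan-2-yl)hexanal; 5 tert-butyl 2-[(diethoxyphosphoryl)methyl]prop-2-enoate
Product: 6 tert-butyl (3E,5R)-2-methylidene-8-oxo-5-(propan-2-yl)non-3-enoate
Conditions: 5, NaH, THF, 0 °C; then 3, −78 → 0 °C; aq NH4Cl; product kept cold and dilute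
Reagents that add atoms: none
Why: Horner–Wadsworth–Emmons olefination with an allylic phosphonate, a known route to (E)-2-alkoxycarbonyl-1,3-dienes, in which the aldehyde should react in preference to the methyl ketone and the low temperature should limit epimerisation of the alpha centre.

Step 4
Reactants: 7 2-(trimethylsilyl)ethanol
Product: 8 2-(trimethylsilyl)ethyl 1H-imidazole-1-carboxylate
Conditions: 1,1'-carbonyldiimidazole, CH2Cl2, 0 °C → rt
Reagents that add atoms: 1,1'-carbonyldiimidazole, O=C(n1ccnc1)n1ccnc1
Why: Acyl substitution of one imidazole of carbonyldiimidazole by the primary alcohol gives the alkoxycarbonyl imidazole.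

Step 5
Reactants: 6 tert-butyl (3E,5R)-2-methylidene-8-oxo-5-(propan-2-yl)non-3-enoate; 8 2-(trimethylsilyl)ethyl 1H-imidazole-1-carboxylate
Product: 9 1-tert-butyl 10-[2-(trimethylsilyl)ethyl] (3E,5R)-2-methylidene-8-oxo-5-(propan-2-yl)dec-3-enedioate
Conditions: LiN(SiMe3)2 (1.05 equiv), THF, −78 °C; then 8, −78 → −40 °C; aq NH4Cl
Reagents that add atoms: none
Why: Claisen-type C-acylation (Mander-type) of the kinetic methyl-side lithium enolate by the alkoxycarbonyl imidazole, whose tetrahedral adduct should survive until work-up so that one equivalent of base suffices.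

Step 6
Reactants: 9 1-tert-butyl 10-[2-(trimethylsilyl)ethyl] (3E,5R)-2-methylidene-8-oxo-5-(propan-2-yl)dec-3-enedioate
Product: 10 1-tert-butyl 10-[2-(trimethylsilyl)ethyl] (3E,5R)-9-diazo-2-methylidene-8-oxo-5-(propan-2-yl)dec-3-enedioate
Conditions: 4-acetamidobenzenesulfonyl azide, Et3N, MeCN, 0 °C → rt
Reagents that add atoms: 4-acetamidobenzenesulfonyl azide, CC(=O)Nc1ccc(cc1)S(=O)(=O)N=[N+]=[N-]
Why: Regitz diazo transfer to the doubly activated methylene of the β-keto ester.

Step 7
Reactants: 10 1-tert-butyl 10-[2-(trimethylsilyl)ethyl] (3E,5R)-9-diazo-2-methylidene-8-oxo-5-(propan-2-yl)dec-3-enedioate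
Product: 11 2-(trimethylsilyl)ethyl 7-[1-(tert-butoxycarbonyl)ethenyl]-2-oxo-5-(propan-2-yl)bicyclo[4.1.0]heptane-1-carboxylate (isopropyl anti to the cyclopropane; acrylate unit exo and cis to the ring ester)
Conditions: Cu(CF3COCHCOCF3)2 (5 mol%), ClCH2CH2Cl, 65 °C, slow addition of 10 (final 0.005 M)
Reagents that add atoms: none
Why: Loss of N2 from 10 on copper gives an electrophilic copper carbene at the carbon between the two carbonyls, which adds across the proximal (E)-double bond of the dienoate in a concerted, asynchronous (2+1) cycloaddition. The closest known reaction type is the copper- or dirhodium-catalysed intramolecular cyclopropanation of α-diazo-β-keto esters to 1-alkoxycarbonylbicyclo[4.1.0]heptan-2-ones, including cases on 1,3-dienes that give vinylcyclopropanes. The cyclohexanone closes by 6-exo attack of the carbene carbon on the nearer diene carbon (this is the ring-fusion bond of the target), and the cyclopropane closes in the same event by bonding to the next diene carbon. The new ring-fusion CH centre is controlled by the isopropyl-bearing allylic stereocentre, which should sit pseudo-equatorial in the chair-like tether so that the cyclopropane forms anti to isopropyl; the quaternary centre follows from the obligatory cis ring fusion, and the third cyclopropane centre from stereospecific transfer of the (E)-geometry, which places the acrylate unit cis to the ring ester as the later ring expansion requires. The step needs cyclopropanation to win over 1,5-insertion into the tertiary allylic C–H bond and over attack on the terminal acrylate double bond; a copper carbene is chosen because it disfavours C–H insertion, the conjugated internal alkene is the most nucleophilic site, and the electron-poor acrylate C=C could only be reached through an eight-membered ring.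

Step 8
Reactants: 11 2-(trimethylsilyl)ethyl 7-[1-(tert-butoxycarbonyl)ethenyl]-2-oxo-5-(propan-2-yl)bicyclo[4.1.0]heptane-1-carboxylate
Product: 12 2-(trimethylsilyl)ethyl 7-[1-(tert-butoxycarbonyl)ethenyl]-5-(propan-2-yl)spiro[bicyclo[4.1.0]heptane-2,2'-oxirane]-1-carboxylate (epoxide CH2 cis to the ring ester; epoxide oxygen on the cyclopropane side)
Conditions: Me3S+ I−, KN(SiMe3)2, THF, −10 °C; then 11, −10 → 0 °C
Reagents that add atoms: trimethylsulfonium iodide, C[S+](C)C.[I-]
Why: Corey–Chaykovsky epoxidation of a ketone that cannot enolise toward the quaternary cyclopropane carbon, with the ylide expected to attack anti to the cyclopropane C–C bond (as nucleophiles do with bicyclo[4.1.0]heptan-2-ones), which gives the carbinol configuration of the target.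

Step 9
Reactants: 3 (2R)-5-oxo-2-(propan-2-yl)hexanal
Product: 13 (4R)-4-(propan-2-yl)cyclohex-2-en-1-one ((R)-cryptone)
Conditions: LiOH·H2O (0.2 equiv), i-PrOH, rt
Reagents that add atoms: none
Why: Intramolecular aldol condensation of the methyl ketone onto the aldehyde (Robinson-type ring closure), which should leave the isopropyl-bearing centre untouched under these mild conditions.

Step 10
Reactants: 13 (4R)-4-(propan-2-yl)cyclohex-2-en-1-one
Product: 15 trans-3-ethenyl-4-(propan-2-yl)cyclohex-1-en-1-yl trifluoromethanesulfonate, via bromomagnesium enolate 14 (not isolated)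
Conditions: CH2=CHMgBr, CuBr·SMe2 (10 mol%), THF, −78 °C; then N-(5-chloropyridin-2-yl)bis(trifluoromethanesulfonimide), −78 → 0 °C
Reagents that add atoms: vinylmagnesium bromide, C=C[Mg]Br; N-(5-chloropyridin-2-yl)bis(trifluoromethanesulfonimide), FC(F)(F)S(=O)(=O)N(c1ccc(Cl)cn1)S(=O)(=O)C(F)(F)F
Why: Copper-catalysed conjugate addition of the vinyl Grignard reagent anti to the adjacent isopropyl group, followed by regiospecific O-triflation of the resulting enolate, fixes both the trans relationship and the position of the ring double bond.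

Step 11
Reactants: 15 trans-3-ethenyl-4-(propan-2-yl)cyclohex-1-en-1-yl trifluoromethanesulfonate
Product: 16 trans-3-formyl-4-(propan-2-yl)cyclohex-1-en-1-yl trifluoromethanesulfonate
Conditions: O3, CH2Cl2/MeOH, −78 °C, stopped at consumption of 15; then Me2S, −78 °C → rt
Reagents that add atoms: ozone, [O-][O+]=O
Why: Ozonolysis with reductive work-up should cleave only the vinyl group, because the enol triflate double bond is strongly deactivated toward ozone.

Step 12
Reactants: 16 trans-3-formyl-4-(propan-2-yl)cyclohex-1-en-1-yl trifluoromethanesulfonate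
Product: 17 methyl 2-{hydroxy[trans-6-(propan-2-yl)-3-(trifluoromethanesulfonyloxy)cyclohex-2-en-1-yl]methyl}prop-2-enoate (carbinol epimers)
Conditions: methyl propiolate, i-Bu2AlH, N-methylmorpholine N-oxide, THF, 0 °C; then 16, 0 °C → rt; aq Rochelle salt
Reagents that add atoms: methyl propiolate, C#CC(=O)OC
Why: Vinylalumination, in which the [1-(methoxycarbonyl)vinyl]alane made by hydroalumination of the propiolate adds to the hindered aldehyde, gives the Morita–Baylis–Hillman-type adduct faster than the amine-catalysed reaction would.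

Step 13
Reactants: 17 methyl 2-{hydroxy[trans-6-(propan-2-yl)-3-(trifluoromethanesulfonyloxy)cyclohex-2-en-1-yl]methyl}prop-2-enoate
Product: 18 methyl 2-{hydroxy[trans-3-(hydroxymethyl)-6-(propan-2-yl)cyclohex-2-en-1-yl]methyl}prop-2-enoate (carbinol epimers)
Conditions: Bu3SnCH2OH, Pd(PPh3)4 (5 mol%), LiCl, 1,4-dioxane, 90 °C
Reagents that add atoms: (tributylstannyl)methanol, CCCC[Sn](CCCC)(CCCC)CO
Why: Migita–Kosugi–Stille hydroxymethylation of the vinyl triflate, carried out while the side chain is still a free secondary allylic alcohol that palladium does not ionise.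

Step 14
Reactants: 18 methyl 2-{hydroxy[trans-3-(hydroxymethyl)-6-(propan-2-yl)cyclohex-2-en-1-yl]methyl}prop-2-enoate
Product: 20 methyl (2E)-2-(acetoxymethyl)-3-[trans-3-(acetoxymethyl)-6-(propan-2-yl)cyclohex-2-en-1-yl]prop-2-enoate, via allylic diacetate 19 (not isolated)
Conditions: Ac2O, Et3N, 4-(dimethylamino)pyridine (cat.), CH2Cl2, 0 °C → rt; then 1,4-diazabicyclo[2.2.2]octane (0.5 equiv), THF, 65 °C
Reagents that add atoms: acetic anhydride, CC(=O)OC(C)=O
Why: Acetylation followed by the amine-mediated SN2'/SN2 1,3-transposition of the Morita–Baylis–Hillman acetate, which is known to give the thermodynamically favoured (E)-2-(acetoxymethyl)alk-2-enoate and leaves the ordinary ring allylic acetate alone.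

Step 15
Reactants: 20 methyl (2E)-2-(acetoxymethyl)-3-[trans-3-(acetoxymethyl)-6-(propan-2-yl)cyclohex-2-en-1-yl]prop-2-enoate
Product: 21 (2E)-2-(hydroxymethyl)-3-[trans-3-(hydroxymethyl)-6-(propan-2-yl)cyclohex-2-en-1-yl]prop-2-enoic acid
Conditions: LiOH, THF/H2O (3:1), 0 °C → rt; then aq HCl to pH 3
Reagents that add atoms: lithium hydroxide, [Li+].[OH-]
Why: Saponification of the methyl ester and both acetates, which cannot lactonise or change the alkene geometry.

Step 16
Reactants: 12 spiro-epoxide (see step 8); 21 (2E)-2-(hydroxymethyl)-3-[trans-3-(hydroxymethyl)-6-(propan-2-yl)cyclohex-2-en-1-yl]prop-2-enoic acid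
Product: 22 tertiary alcohol in which the epoxide CH2 of 12 carries the acyloxy group of 21 (cyclopropane, both esters and all stereocentres unchanged)
Conditions: Cs2CO3 (0.2 equiv), DMF, 70 °C
Reagents that add atoms: none
Why: SN2 opening of the 2,2-disubstituted epoxide at its CH2 terminus by the cesium carboxylate, which joins the two halves and frees the tertiary alcohol without touching the C–O bond at the quaternary carbon.

Step 17
Reactants: 22 tertiary alcohol from step 16
Product: 24 tert-butyl ester of the target (trans-fused seven-membered lactone), via tetrabutylammonium cyclopropanecarboxylate 23 (not isolated)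
Conditions: Bu4NF (1.2 equiv, dried), THF, 0 → 50 °C; then AcOH
Reagents that add atoms: none
Why: Proposed new method: fluoride cleaves the 2-(trimethylsilyl)ethyl ester to the ammonium carboxylate, whose oxygen, held cis to the acrylate on the cyclopropane, should add to the acrylate CH2 terminus through a six-membered transition state while the developing ester enolate opens the adjacent cyclopropane bond (a cyclopropylcarbinyl-anion fragmentation, equivalent to an anionic retro-Claisen shift) to give the ε-lactone enolate, with about 27 kcal/mol of ring strain and hydrogen bonding from the neighbouring tertiary OH paying for the enolate, and protonation on the face vacated by the cyclopropane bond giving the trans-fused lactone; the closest known reaction types are the retro-Claisen rearrangement of cis-2-vinylcyclopropanecarbonyl compounds to 2,5-dihydrooxepines and homoconjugate 1,7-additions of nucleophiles to activated vinylcyclopropanes.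

Step 18
Reactants: 24 tert-butyl ester of the target
Product: 26 CNP0361406.2 (target acid), via persilylated acid 25 (not isolated)
Conditions: Me3SiOTf, 2,6-lutidine, CH2Cl2, 0 °C; then aq citric acid, THF, rt
Reagents that add atoms: none
Why: Silyl triflate-mediated cleavage of the tert-butyl ester (loss of 2-methylpropene from the O-silylated ester) under buffered aprotic conditions, in which the three alcohols are silylated in the flask and freed again with the silyl ester on mild acidic work-up.

**Compound list**

1 | 3-methylbutanal | CC(C)CC=O | starting material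
2 | but-3-en-2-one | CC(=O)C=C | starting material
3 | (2R)-5-oxo-2-(propan-2-yl)hexanal | CC(C)[C@H](C=O)CCC(C)=O | intermediate
4 | tert-butyl 2-(bromomethyl)prop-2-enoate | C=C(CBr)C(=O)OC(C)(C)C | starting material
5 | tert-butyl 2-[(diethoxyphosphoryl)methyl]prop-2-enoate | C=C(CP(=O)(OCC)OCC)C(=O)OC(C)(C)C | intermediate
6 | tert-butyl (3E,5R)-2-methylidene-8-oxo-5-(propan-2-yl)non-3-enoate | CC(C)[C@H](/C=C/C(=C)C(=O)OC(C)(C)C)CCC(C)=O | intermediate
7 | 2-(trimethylsilyl)ethanol | C[Si](C)(C)CCO | starting material
8 | 2-(trimethylsilyl)ethyl 1H-imidazole-1-carboxylate | C[Si](C)(C)CCOC(=O)n1ccnc1 | intermediate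
9 | 1-tert-butyl 10-[2-(trimethylsilyl)ethyl] (3E,5R)-2-methylidene-8-oxo-5-(propan-2-yl)dec-3-enedioate | CC(C)[C@H](/C=C/C(=C)C(=O)OC(C)(C)C)CCC(=O)CC(=O)OCC[Si](C)(C)C | intermediate
10 | 1-tert-butyl 10-[2-(trimethylsilyl)ethyl] (3E,5R)-9-diazo-2-methylidene-8-oxo-5-(propan-2-yl)dec-3-enedioate | CC(C)[C@H](/C=C/C(=C)C(=O)OC(C)(C)C)CCC(=O)C(=[N+]=[N-])C(=O)OCC[Si](C)(C)C | intermediate
11 | 2-(trimethylsilyl)ethyl 7-[1-(tert-butoxycarbonyl)ethenyl]-2-oxo-5-(propan-2-yl)bicyclo[4.1.0]heptane-1-carboxylate (isopropyl anti to cyclopropane, acrylate cis to ring ester) | CC(C)[C@H]1CCC(=O)[C@]2(C(=O)OCC[Si](C)(C)C)[C@@H](C(=C)C(=O)OC(C)(C)C)[C@H]12 | intermediate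
12 | spiro-epoxide of 11 (epoxide CH2 cis to ring ester) | CC(C)[C@H]1CC[C@@]3(CO3)[C@]2(C(=O)OCC[Si](C)(C)C)[C@@H](C(=C)C(=O)OC(C)(C)C)[C@H]12 | intermediate
13 | (4R)-4-(propan-2-yl)cyclohex-2-en-1-one | CC(C)[C@H]1CCC(=O)C=C1 | intermediate
14 | bromomagnesium enolate of trans-3-ethenyl-4-(propan-2-yl)cyclohexanone | C=C[C@H]1C=C(O[Mg]Br)CC[C@@H]1C(C)C | intermediate
15 | trans-3-ethenyl-4-(propan-2-yl)cyclohex-1-en-1-yl trifluoromethanesulfonate | C=C[C@H]1C=C(OS(=O)(=O)C(F)(F)F)CC[C@@H]1C(C)C | intermediate
16 | trans-3-formyl-4-(propan-2-yl)cyclohex-1-en-1-yl trifluoromethanesulfonate | O=C[C@H]1C=C(OS(=O)(=O)C(F)(F)F)CC[C@@H]1C(C)C | intermediate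
17 | methyl 2-{hydroxy[trans-6-(propan-2-yl)-3-(trifluoromethanesulfonyloxy)cyclohex-2-en-1-yl]methyl}prop-2-enoate (carbinol epimers) | C=C(C(=O)OC)C(O)[C@H]1C=C(OS(=O)(=O)C(F)(F)F)CC[C@@H]1C(C)C | intermediate
18 | methyl 2-{hydroxy[trans-3-(hydroxymethyl)-6-(propan-2-yl)cyclohex-2-en-1-yl]methyl}prop-2-enoate (carbinol epimers) | C=C(C(=O)OC)C(O)[C@H]1C=C(CO)CC[C@@H]1C(C)C | intermediate
19 | diacetate of 18 (carbinol epimers) | C=C(C(=O)OC)C(OC(C)=O)[C@H]1C=C(COC(C)=O)CC[C@@H]1C(C)C | intermediate
20 | methyl (2E)-2-(acetoxymethyl)-3-[trans-3-(acetoxymethyl)-6-(propan-2-yl)cyclohex-2-en-1-yl]prop-2-enoate | COC(=O)/C(=C/[C@H]1C=C(COC(C)=O)CC[C@@H]1C(C)C)COC(C)=O | intermediate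
21 | (2E)-2-(hydroxymethyl)-3-[trans-3-(hydroxymethyl)-6-(propan-2-yl)cyclohex-2-en-1-yl]prop-2-enoic acid | OC(=O)/C(=C/[C@H]1C=C(CO)CC[C@@H]1C(C)C)CO | intermediate
22 | coupled cyclopropane: tertiary alcohol with the acyl group of 21 on the carbinol CH2O | CC(C)[C@H]1CC[C@@](O)(COC(=O)/C(=C/[C@H]3C=C(CO)CC[C@@H]3C(C)C)CO)[C@]2(C(=O)OCC[Si](C)(C)C)[C@@H](C(=C)C(=O)OC(C)(C)C)[C@H]12 | intermediate
23 | tetrabutylammonium cyclopropanecarboxylate from 22 | CC(C)[C@H]1CC[C@@](O)(COC(=O)/C(=C/[C@H]3C=C(CO)CC[C@@H]3C(C)C)CO)[C@]2(C(=O)[O-])[C@@H](C(=C)C(=O)OC(C)(C)C)[C@H]12.CCCC[N+](CCCC)(CCCC)CCCC | intermediate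
24 | tert-butyl ester of the target | CC(C)[C@H]1CC[C@@](O)(COC(=O)/C(=C/[C@H]2C=C(CO)CC[C@@H]2C(C)C)CO)[C@H]2C(=O)OCC(C(=O)OC(C)(C)C)=C[C@H]12 | intermediate
25 | tris(trimethylsilyl ether) trimethylsilyl ester of the target | CC(C)[C@H]1CC[C@@](O[Si](C)(C)C)(COC(=O)/C(=C/[C@H]2C=C(CO[Si](C)(C)C)CC[C@@H]2C(C)C)CO[Si](C)(C)C)[C@H]2C(=O)OCC(C(=O)O[Si](C)(C)C)=C[C@H]12 | intermediate
26 | CNP0361406.2 | CC(C)[C@H]1CC[C@@](O)(COC(=O)/C(=C/[C@H]2C=C(CO)CC[C@@H]2C(C)C)CO)[C@H]2C(=O)OCC(C(=O)O)=C[C@H]12 | target

**Step count and risks**

Total step count: 18. Longest linear sequence: 11 steps (steps 1, 9, 10, 11, 12, 13, 14, 15, 16, 17, 18).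

Steps most likely to fail:

1. Step 17 (proposed new method). The carboxylate addition to the acrylate may reverse faster than the cyclopropane fragments, since the leaving carbanion is stabilised only by the new lactone carbonyl, and prolonged basic heating may bring on retro-aldol cleavage of the β-hydroxy lactone. The fallback opens the ring by a radical chain, using known chemistry. It sets out from 22: PhSH with azobisisobutyronitrile (benzene, 75 °C) adds a thiyl radical to the acrylate CH2, the cyclopropylcarbinyl radical opens to the ester-stabilised radical, and hydrogen transfer should give the ring-opened allyl phenyl sulfide F1. Bu4NF then frees the carboxylic acid F2. S-methylation (MeOTf, 2,6-di-tert-butylpyridine, CH2Cl2, 0 °C) followed by Cs2CO3 lets the carboxylate displace methyl phenyl sulfide from the allylic sulfonium salt, closing the lactone and coming back to the route at 24.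

2. Step 7 (key step). The carbene may insert into the tertiary allylic C–H bond (a cyclopentanone), or the cyclopropane may form on the alkene face syn to isopropyl. The fallback replaces the diazo compound by a hypervalent iodine ylide, which cyclopropanates at room temperature. It sets out from 9: PhI(OAc)2 and KOH in MeOH at 0 °C should give the phenyliodonium ylide F3, and CuCl (cat.) in CH2Cl2 at rt should then deliver the cyclopropane with loss of iodobenzene, coming back to the route at 11.

3. Step 8. The sulfonium ylide may act as a soft nucleophile on the doubly activated vinylcyclopropane acrylate (1,7-addition with ring opening) instead of adding to the hindered ketone. The fallback uses a hard lithium carbenoid at low temperature. It sets out from 11: ICH2Cl and MeLi·LiBr in THF at −78 °C (chloromethyllithium made in the flask) should add to the ketone from the same face and give, after a cold quench, the chlorohydrin F4. K2CO3 in MeCN at rt then closes the epoxide, coming back to the route at 12.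

**Further compounds**

F1 | step 17 | 2-(trimethylsilyl)ethyl ester of the ring-opened allyl phenyl sulfide (cyclohexane with ester and (Z)-CH=C(CO2t-Bu)CH2SPh side chain trans) | CC(C)[C@H]1CC[C@@](O)(COC(=O)/C(=C/[C@H]2C=C(CO)CC[C@@H]2C(C)C)CO)[C@@H](C(=O)OCC[Si](C)(C)C)[C@@H]1/C=C(\CSc3ccccc3)C(=O)OC(C)(C)C
F2 | step 17 | carboxylic acid from F1 | CC(C)[C@H]1CC[C@@](O)(COC(=O)/C(=C/[C@H]2C=C(CO)CC[C@@H]2C(C)C)CO)[C@@H](C(=O)O)[C@@H]1/C=C(\CSc3ccccc3)C(=O)OC(C)(C)C
F3 | step 7 | phenyliodonium ylide of 9 | CC(C)[C@H](/C=C/C(=C)C(=O)OC(C)(C)C)CCC(=O)[C-]([I+]c1ccccc1)C(=O)OCC[Si](C)(C)C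
F4 | step 8 | chlorohydrin from 11 (CH2Cl cis to ring ester) | CC(C)[C@H]1CC[C@@](O)(CCl)[C@]2(C(=O)OCC[Si](C)(C)C)[C@@H](C(=C)C(=O)OC(C)(C)C)[C@H]12
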